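The plan rests on cutting the O1–C2 bond of the dihydropyran ring, C2 being pinane C2. Palladium(II) and the enol oxygen of a 2-alkylsyncarpic acid add to the same face of a pin-2-ene C2=C3 bond. Pd–H loss towards pinane C4 then frees the spiro ether, so one operation closes the pyran and sets the quaternary spiro centre. It exploits the C6 gem-dimethyl bridge of the bicyclo[3.1.1]heptene, which leaves only one alkene face open. The precursor is the enolised tetramethylcyclohexanetrione bearing at C4a an (S)-CH(isobutyl)CH2 chain that ends at pinene C2. C4 is set on a simple enoate and the trione ring is built afterwards.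

Key step: step 7

Remark: chromene numbering (O1, C2, C3, C4, C4a, C5–C8, C8a) is used for the pyran/trione part and pinane numbering for the bicycle. Compound 12 is drawn as one enol tautomer; rotation about C4–C4a interchanges its two enol oxygens, so either one closes to the same 13.

Remark: C4 is not installed on an alkylidene trione. With the doubly allylic C3 methylene such an acceptor would tautomerise to a dienol, and it would also take up a Grignard reagent without the catalyst. The sense of induction in step 2 is assigned by analogy with alkyl additions to simple (E)-2-enoates, and both ligand antipodes are commercial.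

Step 1
Reactants: 1 (1S,5S)-(−)-β-pinene; 2 methyl propiolate
Product: 3 methyl (2E)-4-[(1R,5S)-6,6-dimethylbicyclo[3.1.1]hept-2-en-2-yl]but-2-enoate
Conditions: EtAlCl2 (30 mol %), CH2Cl2, 0 °C to rt
Reagents that add atoms: none
Why: Lewis-acid-catalysed Alder-ene reaction in which the aluminium-bound propiolate bonds to the exocyclic CH2 on the face away from the gem-dimethyl bridge and takes the C3 hydrogen of that face, which moves the alkene into the ring (C2=C3), gives the E-enoate by syn addition across the alkyne and creates no stereocentre, while the ethylaluminium species scavenges protons that would open the pinane.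

Step 2
Reactants: 3 methyl (2E)-4-[(1R,5S)-6,6-dimethylbicyclo[3.1.1]hept-2-en-2-yl]but-2-enoate; 4 isobutylmagnesium bromide
Product: 5 methyl (3S)-3-{[(1R,5S)-6,6-dimethylbicyclo[3.1.1]hept-2-en-2-yl]methyl}-5-methylhexanoate
Conditions: CuI (3 mol %), (S)-Tol-BINAP (4.5 mol %), t-BuOMe, −40 °C; sat. aq. NH4Cl
Reagents that add atoms: none
Why: Copper(I)/chiral diphosphine-catalysed asymmetric conjugate addition of a Grignard reagent to an (E)-enoate, in which the ligand directs isobutyl to the Si face of the β-carbon (later C4, S), the mono-activated ester shows no uncatalysed 1,4-addition and its doubly allylic CH2 is too weakly acidic to be deprotonated at this temperature, and the enantiopure pinene unit turns any minor epimer into a removable diastereomer.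

Step 3
Reactants: 5 methyl (3S)-3-{[(1R,5S)-6,6-dimethylbicyclo[3.1.1]hept-2-en-2-yl]methyl}-5-methylhexanoate
Product: 6 (3S)-3-{[(1R,5S)-6,6-dimethylbicyclo[3.1.1]hept-2-en-2-yl]methyl}-5-methylhexanoic acid
Conditions: LiOH, THF/MeOH/H2O, rt; then cold 1 M HCl to pH 3
Reagents that add atoms: lithium hydroxide, [Li+].[OH-]
Why: Ester saponification, in which the stereocentre is β to the carbonyl group and cannot epimerise and the brief cold acidification spares the pinene alkene.

Step 4
Reactants: 7 2,2,4,4-tetramethylcyclobutane-1,3-dione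
Product: 8 methyl 2,2,4-trimethyl-3-oxopentanoate
Conditions: NaOMe (5 mol %), MeOH, reflux
Reagents that add atoms: methanol, CO
Why: Methoxide adds to one carbonyl group of the strained, non-enolisable 1,3-dione and retro-Claisen ring opening gives the β-keto ester, whose only acidic C–H is the isopropyl methine needed in step 5.

Step 5
Reactants: 6 (3S)-3-{[(1R,5S)-6,6-dimethylbicyclo[3.1.1]hept-2-en-2-yl]methyl}-5-methylhexanoic acid; 8 methyl 2,2,4-trimethyl-3-oxopentanoate
Product: 11 methyl (7S)-7-{[(1R,5S)-6,6-dimethylbicyclo[3.1.1]hept-2-en-2-yl]methyl}-2,2,4,4,9-pentamethyl-3,5-dioxodecanoate, via acid chloride 9 (not isolated), via lithium enolate 10 (not isolated)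
Conditions: 6, Me2C=C(Cl)NMe2, CH2Cl2, 0 °C; separately 8 (2.2 equiv), LDA (2.2 equiv), THF, −78 °C; combine, −78 to −30 °C
Reagents that add atoms: none
Why: C-acylation of a preformed lithium ketone enolate with an acid chloride (crossed Claisen-type acylation, the way the parent triketo ester of syncarpic acid is assembled), in which the neutral chloroenamine makes the acid chloride without HCl so the pinene survives, the excess enolate absorbs the proton of the more acidic product and no stereocentre is touched.

Step 6
Reactants: 11 methyl (7S)-7-{[(1R,5S)-6,6-dimethylbicyclo[3.1.1]hept-2-en-2-yl]methyl}-2,2,4,4,9-pentamethyl-3,5-dioxodecanoate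
Product: 12 2-{(2S)-1-[(1R,5S)-6,6-dimethylbicyclo[3.1.1]hept-2-en-2-yl]-4-methylpentan-2-yl}-3-hydroxy-4,4,6,6-tetramethylcyclohex-2-ene-1,5-dione
Conditions: KOt-Bu (1.5 equiv), THF, 0 °C to rt; then cold 1 M HCl
Reagents that add atoms: none
Why: Dieckmann condensation in which the only enolisable position (the future C4a methylene) attacks the methyl ester in a 6-exo-trig closure favoured by two gem-dimethyl groups, deprotonation of the acidic trione drives the reaction, and C4 is left untouched.

Step 7
Reactants: 12 2-{(2S)-1-[(1R,5S)-6,6-dimethylbicyclo[3.1.1]hept-2-en-2-yl]-4-methylpentan-2-yl}-3-hydroxy-4,4,6,6-tetramethylcyclohex-2-ene-1,5-dione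
Product: 13 (1R,2S,4'S,5R)-6,6,6',6',8',8'-hexamethyl-4'-(2-methylpropyl)-3',4'-dihydrospiro[bicyclo[3.1.1]hept-3-ene-2,2'-chromene]-5',7'(6'H,8'H)-dione (O1 anti to the gem-dimethyl bridge)
Conditions: Pd(TFA)2 (10 mol %), pyridine (40 mol %), Na2CO3 (2 equiv), 3 Å MS, O2 (1 atm), toluene, 80 °C
Reagents that add atoms: none
Why: Carbonate-assisted exchange of trifluoroacetate places the enolate oxygen on palladium(II), the C2=C3 alkene binds through its only accessible face, and migratory insertion into the Pd–O bond forms O1–C2 and C3–Pd on that face, after which syn β-hydride elimination with the cofacial pinane C4–H gives 13 and a Pd–H that oxygen returns to palladium(II). The closest known reaction type is the aerobic Wacker-type oxidative cyclisation of phenols, alcohols and 1,3-dicarbonyl enols onto trisubstituted alkenes with chloride-free Pd(TFA)2/pyridine. The pyran ring closes in the 6-exo-trig mode, the 7-endo alternative being disfavoured by ring size and by the preference of oxygen for the more substituted alkene carbon. The new stereocentre C2 is controlled by the C6 gem-dimethyl bridge: metal and oxygen have to arrive together on the unshielded face, so O1 ends anti and C3 syn to the bridge as in 14, whereas outer-sphere attack, the usual course for carboxylate-like nucleophiles, would have to pass through the blocked face. The step needs oxypalladation to outrun allylic C–H palladation and dehydrogenation across C4a–C4; the pre-bound enolate, the non-polar medium and the absence of chloride and acetate favour it, C2 bears no hydrogen so elimination can only go towards C4, and the C5 bridgehead stops chain walking. Because C2 never carries a positive charge or an unpaired electron the four-membered ring stays intact, and palladium(0) cannot ionise the new allylic C–O bond since it would have to approach from the bridged face.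

Step 8
Reactants: 13 (1R,2S,4'S,5R)-6,6,6',6',8',8'-hexamethyl-4'-(2-methylpropyl)-3',4'-dihydrospiro[bicyclo[3.1.1]hept-3-ene-2,2'-chromene]-5',7'(6'H,8'H)-dione
Product: 14 (1R,2R,4'S,5S)-6,6,6',6',8',8'-hexamethyl-4'-(2-methylpropyl)-3',4'-dihydrospiro[bicyclo[3.1.1]heptane-2,2'-chromene]-5',7'(6'H,8'H)-dione (CNP0231252.1)
Conditions: 2-nitrobenzenesulfonyl hydrazide (excess), Et3N, CH2Cl2, rt
Reagents that add atoms: none
Why: Diimide reduction (concerted syn transfer of two hydrogens) takes the strained cis-disubstituted pinane C3=C4 alkene but not the tetrasubstituted push–pull C4a=C8a alkene or the ketones, cannot cleave the tertiary allylic C–O bond as hydrogenation over palladium might, and forms no stereocentre.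

Compound list
1 | (1S,5S)-(−)-β-pinene | C=C1CC[C@H]2C[C@@H]1C2(C)C | starting material
2 | methyl propiolate | C#CC(=O)OC | starting material
3 | methyl (2E)-4-[(1R,5S)-6,6-dimethylbicyclo[3.1.1]hept-2-en-2-yl]but-2-enoate | COC(=O)/C=C/CC1=CC[C@H]2C[C@@H]1C2(C)C | intermediate
4 | isobutylmagnesium bromide | CC(C)C[Mg]Br | starting material
5 | methyl (3S)-3-{[(1R,5S)-6,6-dimethylbicyclo[3.1.1]hept-2-en-2-yl]methyl}-5-methylhexanoate | CC(C)C[C@@H](CC1=CC[C@H]2C[C@@H]1C2(C)C)CC(=O)OC | intermediate
6 | (3S)-3-{[(1R,5S)-6,6-dimethylbicyclo[3.1.1]hept-2-en-2-yl]methyl}-5-methylhexanoic acid | CC(C)C[C@@H](CC1=CC[C@H]2C[C@@H]1C2(C)C)CC(=O)O | intermediate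
7 | 2,2,4,4-tetramethylcyclobutane-1,3-dione | CC1(C)C(=O)C(C)(C)C1=O | starting material
8 | methyl 2,2,4-trimethyl-3-oxopentanoate | COC(=O)C(C)(C)C(=O)C(C)C | intermediate
9 | (3S)-3-{[(1R,5S)-6,6-dimethylbicyclo[3.1.1]hept-2-en-2-yl]methyl}-5-methylhexanoyl chloride (not isolated) | CC(C)C[C@@H](CC1=CC[C@H]2C[C@@H]1C2(C)C)CC(=O)Cl | intermediate
10 | lithium enolate of 8 (not isolated) | [Li+].COC(=O)C(C)(C)C([O-])=C(C)C | intermediate
11 | methyl (7S)-7-{[(1R,5S)-6,6-dimethylbicyclo[3.1.1]hept-2-en-2-yl]methyl}-2,2,4,4,9-pentamethyl-3,5-dioxodecanoate | CC(C)C[C@@H](CC1=CC[C@H]2C[C@@H]1C2(C)C)CC(=O)C(C)(C)C(=O)C(C)(C)C(=O)OC | intermediate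
12 | 2-alkylsyncarpic acid bearing the pin-2-ene unit, (S) at C4 (precursor of the key step) | CC(C)C[C@@H](CC1=CC[C@H]2C[C@@H]1C2(C)C)C1=C(O)C(C)(C)C(=O)C(C)(C)C1=O | intermediate
13 | pinane 3,4-didehydro analogue of the target, O1 anti to the gem-dimethyl bridge (product of the key step) | CC(C)C[C@H]1C[C@@]2(C=C[C@H]3C[C@@H]2C3(C)C)OC2=C1C(=O)C(C)(C)C(=O)C2(C)C | intermediate
14 | CNP0231252.1, (1R,2R,4'S,5S)-spiro[pinane-2,2'-chromene]dione | CC(C)C[C@H]1C[C@@]2(CC[C@H]3C[C@@H]2C3(C)C)OC2=C1C(=O)C(C)(C)C(=O)C2(C)C | target

Total step count: 8. Longest linear sequence: 7 (steps 1, 2, 3, 5, 6, 7, 8).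

Steps most likely to fail

Step 7. The acidic enolate may bind palladium too weakly for insertion into the hindered trisubstituted alkene. Allylic C–H palladation of the pinene, dehydrogenation across C4a–C4 or autoxidation of the enol under oxygen could then consume 12. Fallback: give up oxypalladation and form O1–C2 and C3–C4 together by an inverse-electron-demand hetero-Diels–Alder reaction, known chemistry for alkylidene triones and exocyclic terpene alkenes.
- The fallback sets out from 1.
- Syncarpic acid and isovaleraldehyde are condensed (Knoevenagel, catalytic ethylenediammonium diacetate) to 2,2,4,4-tetramethyl-6-(3-methylbutylidene)cyclohexane-1,3,5-trione F1.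
- F1 is heated with 1. The oxadiene should add to the exocyclic alkene from the face away from the bridge, with oxygen going to C2.
- C4 is not controlled, so the C4' epimer of the target F2 has to be removed by chromatography.
- The fallback comes back to the route at 14.

Step 5. The hindered tetrasubstituted enolate may be acylated on oxygen, or may act as a base and turn the acid chloride into a ketene that oligomerises. Fallback: make the C5–C6 bond by an aldol addition, where O-attack is not productive, and adjust the oxidation state afterwards.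
- The fallback sets out from 5.
- DIBAL-H at −78 °C gives (3S)-3-{[(1R,5S)-6,6-dimethylbicyclo[3.1.1]hept-2-en-2-yl]methyl}-5-methylhexanal F3.
- Addition of lithium enolate 10 at −78 °C gives methyl (7S)-5-hydroxy-7-{[(1R,5S)-6,6-dimethylbicyclo[3.1.1]hept-2-en-2-yl]methyl}-2,2,4,4,9-pentamethyl-3-oxodecanoate F4 as both carbinol epimers.
- Buffered DMP oxidation brings the sequence back to the route at 11.

Step 2. The β-branched Grignard reagent may transfer slowly and with poor facial selectivity under ligand control, or 1,2-addition may compete. Fallback: replace catalyst control by a covalently bound oxazolidinone auxiliary.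
- The fallback sets out from 3.
- Saponification (LiOH, 0 °C) gives (2E)-4-[(1R,5S)-6,6-dimethylbicyclo[3.1.1]hept-2-en-2-yl]but-2-enoic acid F5.
- DCC/DMAP coupling with (R)-4-phenyl-1,3-oxazolidin-2-one gives the N-enoyl imide F6.
- iBuMgBr/CuBr·SMe2 (THF/Me2S, −40 °C) should add to the magnesium-chelated s-cis conformer on the face away from the phenyl group (the Si face of the β-carbon) to give the (3S)-imide F7.
- LiOH/H2O2 removes the auxiliary and the sequence comes back to the route at 6.

Further compounds
F1 | step 7 | 2,2,4,4-tetramethyl-6-(3-methylbutylidene)cyclohexane-1,3,5-trione | CC(C)CC=C1C(=O)C(C)(C)C(=O)C(C)(C)C1=O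
F2 | step 7 | C4' epimer of the target, (1R,2R,4'R,5S) | CC(C)C[C@@H]1C[C@@]2(CC[C@H]3C[C@@H]2C3(C)C)OC2=C1C(=O)C(C)(C)C(=O)C2(C)C
F3 | step 5 | (3S)-3-{[(1R,5S)-6,6-dimethylbicyclo[3.1.1]hept-2-en-2-yl]methyl}-5-methylhexanal | CC(C)C[C@@H](CC1=CC[C@H]2C[C@@H]1C2(C)C)CC=O
F4 | step 5 | methyl (7S)-5-hydroxy-7-{[(1R,5S)-6,6-dimethylbicyclo[3.1.1]hept-2-en-2-yl]methyl}-2,2,4,4,9-pentamethyl-3-oxodecanoate (both C5 epimers) | CC(C)C[C@@H](CC1=CC[C@H]2C[C@@H]1C2(C)C)CC(O)C(C)(C)C(=O)C(C)(C)C(=O)OC
F5 | step 2 | (2E)-4-[(1R,5S)-6,6-dimethylbicyclo[3.1.1]hept-2-en-2-yl]but-2-enoic acid | OC(=O)/C=C/CC1=CC[C@H]2C[C@@H]1C2(C)C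
F6 | step 2 | (4R)-3-{(2E)-4-[(1R,5S)-6,6-dimethylbicyclo[3.1.1]hept-2-en-2-yl]but-2-enoyl}-4-phenyl-1,3-oxazolidin-2-one | O=C(/C=C/CC1=CC[C@H]2C[C@@H]1C2(C)C)N1[C@H](c2ccccc2)COC1=O
F7 | step 2 | (4R)-3-[(3S)-3-{[(1R,5S)-6,6-dimethylbicyclo[3.1.1]hept-2-en-2-yl]methyl}-5-methylhexanoyl]-4-phenyl-1,3-oxazolidin-2-one | CC(C)C[C@@H](CC1=CC[C@H]2C[C@@H]1C2(C)C)CC(=O)N1[C@H](c2ccccc2)COC1=O
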